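The constants 3370 M⁻¹ s⁻¹ and 242 M⁻¹ s⁻¹ belong to the two things a living end can do when it meets free monomer: add a unit and live on, or become dead end A.

    initiator + impurity → spent initiator B (k1 = 6.52 × 10⁶ M⁻¹ s⁻¹)
    free monomer + living end → monomer in chains + living end, rate k2*[living end]*[free monomer] (k2 = 3370 M⁻¹ s⁻¹)
    free monomer + initiator → living end + monomer in chains (k3 = 484 M⁻¹ s⁻¹)
    living end + free monomer → dead end A (k4 = 242 M⁻¹ s⁻¹)

| flask | free monomer | initiator | impurity | time |
|---|---|---|---|---|
| birch | 2.0 × 10⁻⁴ M | 4.8 mol% | 3.4 µM | 10 min |
| elm | 3.0 × 10⁻⁴ M | 4.8 mol% | 3.4 µM | 10 min |

- the average divides the monomer in chains by the number of chains begun, living and dead together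
- run time (birch): 10 min

- which of the two ends with the longer chains by the average number of monomer units in a chain (chains begun, living or dead) ("neither" if they lie within 10%) (birch / elm / neither)
- average number of monomer units in a chain (chains begun, living or dead) at the end, birch
- average number of monomer units in a chain (chains begun, living or dead) at the end, elm

Taken by itself, growth gives a living end no stopping point, so the constants set no length. Adding death changes that. Both rates carry the same product, c(living end) · c(free monomer), so the fraction of living ends left after one meeting does not depend on concentration:

fraction left per meeting = 3370 M⁻¹ s⁻¹ / (3370 M⁻¹ s⁻¹ + 242 M⁻¹ s⁻¹) = 0.933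

Summing the fractions left over successive meetings gives the growth steps per chain, which equal the growth constant over the death constant, the partition ratio. Initiator supplies the first unit, so:

length = 1 + 0.933 / (1 − 0.933) = 14.9

This average number of units per chain begun, the first unit plus the growth steps before death, contains no charge.

Initiator and impurity come last. At the start in birch, initiator use by free monomer is 0.0044 of its use by impurity, hardly any, so impurity first removes 3.4 µM of initiator. This changes the number of chains, not their length. Each chain takes its length plus one free monomer, the last going into dead end A. The fraction of free monomer left is then: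

birch: 1 − (4.8 mol% · 2.0 × 10⁻⁴ M − 3.4 µM) · (14.9 + 1) / 2.0 × 10⁻⁴ M = 50.6%

elm: 1 − (4.8 mol% · 3.0 × 10⁻⁴ M − 3.4 µM) · (14.9 + 1) / 3.0 × 10⁻⁴ M = 41.6%

Both fractions stay above zero, so by this reckoning free monomer remains in both flasks after the last chain has ended. Even at these lower monomer levels, the fraction of living ends left after 10 min reckons to about 4.12 × 10⁻⁷ in birch and 1.35 × 10⁻⁸ in elm. Initiator, with its larger constant, runs down faster. My reckoning therefore gives 14.9 for both flasks, which puts them within 10% of each other.

The forecast gives 14.9 for birch and 14.9 for elm, and so neither, on the ground that “growth and death both scale with free monomer”.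

The simulation gives 14.9 for birch and 14.9 for elm, so the verdict is neither.

Birch with 8.0 × 10⁻⁴ M of free monomer, at the same loading and time, has the same fraction left per meeting and so the same 14.9 units per chain. It begins 35.0 µM of chains, which leaves 30.3% of its free monomer by the same reckoning. The simulation of that flask reads a length of 14.9, with free monomer at 30.3% of its charge.

The constants were set for the occasion, and the outcome is calculated.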